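**Retrosynthetic overview**

- Mururin C is read as an oxidised 8–5' neolignan. O1–C2 and C3–C3a of the furan join a cinnamate unit (ring C, C2, C3 and the formyl carbon) to a guaiacyl-propanoid unit (ring A, with C3a and C7a–O1).
- Last disconnection: one of the two equivalent methyl ethers flanking the ring C phenol. Before that, the CHO and the hydroxypropyl chain go back to two methyl esters (global reduction, then oxidation of the heterobenzylic alcohol only).
- The benzofuran goes back to a trans-2,3-dihydrobenzofuran by dehydrogenation; its two stereocentres are relay centres only.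
- The dihydrofuran is the only ring formed (rings A and C are bought). It is closed by Ag2O radical cross-coupling of methyl sinapate (through C8) with methyl dihydroferulate (through C5), then phenol addition to the quinone methide.
- Both partners come from sinapic acid and dihydroferulic acid by esterification.

Key step: step 3

Remark: mururin C has no stereocentre; compounds 5–7 are racemic, are drawn as one enantiomer, and lose both centres in step 5.

**Route**

Step 1
Reactants: 1 sinapic acid
Product: 2 methyl (E)-sinapate
Conditions: MeOH, H2SO4 (cat.), reflux
Reagents that add atoms: methanol, CO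
Why: Fischer esterification in excess methanol should convert the acid into its methyl ester without touching the phenol or the (E)-alkene.

Step 2
Reactants: 3 3-(4-hydroxy-3-methoxyphenyl)propanoic acid (dihydroferulic acid)
Product: 4 methyl 3-(4-hydroxy-3-methoxyphenyl)propanoate (methyl dihydroferulate)
Conditions: MeOH, H2SO4 (cat.), reflux
Reagents that add atoms: methanol, CO
Why: Fischer esterification of the saturated acid should proceed cleanly and leave the phenol free for the oxidation.

Step 3
Reactants: 2 methyl (E)-sinapate; 4 methyl dihydroferulate
Product: 6 racemic methyl trans-2-(4-hydroxy-3,5-dimethoxyphenyl)-7-methoxy-5-(3-methoxy-3-oxopropyl)-2,3-dihydrobenzofuran-3-carboxylate, via p-quinone methide 5 (not isolated)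
Conditions: Ag2O (1.2 equiv), 4 (3 equiv), PhH–acetone 2:1, rt, dark, N2; 2 added slowly over several hours
Reagents that add atoms: none
Why: Ag2O removes one electron and one proton from each phenol; the sinapate radical, whose ring carbons ortho to oxygen both carry methoxy groups, can bond only through C8 or oxygen, and it should combine through C8 with the free ortho carbon C5 of the dihydroferulate radical to form the C3–C3a bond. Tautomerisation of the ring A dienone restores the guaiacyl phenol and leaves ring C as p-quinone methide 5, whose methide carbon is then attacked by that phenol oxygen in a 5-exo-trig oxa-conjugate addition that forms O1–C2, closes the dihydrofuran and rearomatises ring C. The closest known reactions are the Ag2O dehydrodimerisation of ferulate esters to trans-2-aryl-2,3-dihydrobenzofuran-3-carboxylates and the radical cross-coupling of hydroxycinnamyl units with guaiacyl phenols in lignin model chemistry. C3 is formed without facial bias (racemate) and C2 is set relative to it in the ring closure, where the aryl group takes the face opposite the ester, and the acidic C3–H allows any cis isomer to equilibrate to trans. The step needs cross-coupling over homocoupling and C5 over O attack on the guaiacyl partner: a dihydrofuran can only come from the cross pair because sinapate has no free ring carbon and dihydroferulate has no conjugated side chain, excess 4 and slow addition of 2 keep the sinapate radical dilute against its 8–8 dimer, and the 8–O–4 ether and the 5–5 biaryl of 4 are to be removed by chromatography.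

Step 4
Reactants: 6 racemic trans-dihydrobenzofuran diester
Product: 7 racemic methyl trans-2-(4-acetoxy-3,5-dimethoxyphenyl)-7-methoxy-5-(3-methoxy-3-oxopropyl)-2,3-dihydrobenzofuran-3-carboxylate
Conditions: Ac2O, pyridine, DMAP (cat.), CH2Cl2, rt
Reagents that add atoms: acetic anhydride, CC(=O)OC(C)=O
Why: DMAP-catalysed O-acetylation of the single, hindered syringyl phenol masks the most easily oxidised group before the quinone oxidant is used, and the weak base should not open the dihydrofuran by β-elimination.

Step 5
Reactants: 7 acetate of the trans-dihydrobenzofuran diester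
Product: 8 methyl 2-(4-acetoxy-3,5-dimethoxyphenyl)-7-methoxy-5-(3-methoxy-3-oxopropyl)benzofuran-3-carboxylate
Conditions: DDQ (1.5 equiv), 1,4-dioxane, reflux
Reagents that add atoms: none
Why: DDQ dehydrogenation, in which hydride abstraction from C2–H (benzylic and next to O1) gives an oxocarbenium ion that loses the acidic C3–H to form the aromatic furan and erase both stereocentres; the acetate keeps ring C from quinone methide chemistry and the side-chain CH2 is less activated than C2–H.

Step 6
Reactants: 8 benzofuran diester acetate
Product: 9 4-[3-(hydroxymethyl)-5-(3-hydroxypropyl)-7-methoxybenzofuran-2-yl]-2,6-dimethoxyphenol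
Conditions: LiAlH4, THF, 0 °C to rt; aq. KNaC4H4O6 (Rochelle salt) work-up
Reagents that add atoms: none
Why: LiAlH4 ester reduction should turn both methyl esters into primary alcohols and cleave the aryl acetate in the same operation, and the non-acidic tartrate work-up avoids ionising the electron-rich benzofuran-3-ylmethanol.

Step 7
Reactants: 9 triol
Product: 10 2-(4-hydroxy-3,5-dimethoxyphenyl)-5-(3-hydroxypropyl)-7-methoxybenzofuran-3-carbaldehyde
Conditions: activated MnO2 (excess), CH2Cl2, rt
Reagents that add atoms: none
Why: Chemoselective MnO2 oxidation acts on benzylic-type alcohols only, so the benzofuran-3-ylmethanol should go to the aldehyde while the saturated primary alcohol stays, and the syringyl phenol, blocked at both ortho positions and at the para position, has no site open for oxidative coupling.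

Step 8
Reactants: 10 syringyl aldehyde
Product: 11 mururin C
Conditions: AlCl3 (excess), pyridine, CH2Cl2, reflux; then 1 M HCl
Reagents that add atoms: none
Why: Lange-type AlCl3–pyridine cleavage of an o-hydroxyaryl methyl ether, in which the aluminium phenoxide chelates one flanking methoxy oxygen and pyridine takes its methyl group; the aluminium catecholate formed no longer activates the second, equivalent methoxy group, and the 7-OMe has no neighbouring phenoxide and should survive.

**Compound list**

1 | sinapic acid | COc1cc(/C=C/C(=O)O)cc(OC)c1O | starting material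
2 | methyl (E)-sinapate | COC(=O)/C=C/c1cc(OC)c(O)c(OC)c1 | intermediate
3 | 3-(4-hydroxy-3-methoxyphenyl)propanoic acid | COc1cc(CCC(=O)O)ccc1O | starting material
4 | methyl 3-(4-hydroxy-3-methoxyphenyl)propanoate | COC(=O)CCc1ccc(O)c(OC)c1 | intermediate
5 | 8–5'-coupled p-quinone methide, racemic, one enantiomer drawn (not isolated) | COC(=O)CCc1cc(OC)c(O)c(c1)[C@@H](C(=O)OC)C=C1C=C(OC)C(=O)C(OC)=C1 | intermediate
6 | racemic methyl (2R*,3R*)-2-(4-hydroxy-3,5-dimethoxyphenyl)-7-methoxy-5-(3-methoxy-3-oxopropyl)-2,3-dihydrobenzofuran-3-carboxylate (trans; 2R,3R drawn) | COC(=O)CCc1cc(OC)c2c(c1)[C@@H](C(=O)OC)[C@H](c1cc(OC)c(O)c(OC)c1)O2 | intermediate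
7 | racemic methyl (2R*,3R*)-2-(4-acetoxy-3,5-dimethoxyphenyl)-7-methoxy-5-(3-methoxy-3-oxopropyl)-2,3-dihydrobenzofuran-3-carboxylate (trans; 2R,3R drawn) | COC(=O)CCc1cc(OC)c2c(c1)[C@@H](C(=O)OC)[C@H](c1cc(OC)c(OC(C)=O)c(OC)c1)O2 | intermediate
8 | methyl 2-(4-acetoxy-3,5-dimethoxyphenyl)-7-methoxy-5-(3-methoxy-3-oxopropyl)benzofuran-3-carboxylate | COC(=O)CCc1cc(OC)c2oc(-c3cc(OC)c(OC(C)=O)c(OC)c3)c(C(=O)OC)c2c1 | intermediate
9 | 4-[3-(hydroxymethyl)-5-(3-hydroxypropyl)-7-methoxybenzofuran-2-yl]-2,6-dimethoxyphenol | OCCCc1cc(OC)c2oc(-c3cc(OC)c(O)c(OC)c3)c(CO)c2c1 | intermediate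
10 | 2-(4-hydroxy-3,5-dimethoxyphenyl)-5-(3-hydroxypropyl)-7-methoxybenzofuran-3-carbaldehyde | COc1cc(-c2oc3c(OC)cc(CCCO)cc3c2C=O)cc(OC)c1O | intermediate
11 | mururin C, 2-(3,4-dihydroxy-5-methoxyphenyl)-5-(3-hydroxypropyl)-7-methoxybenzofuran-3-carbaldehyde | COc1cc(-c2oc3c(OC)cc(CCCO)cc3c2C=O)cc(O)c1O | target

**Step count**

Total: 8 steps. Longest linear sequence: 7 steps (1 or 3 to 11).

**Steps most likely to fail**

Step 3. The cross-coupling may be outrun by 8–8 homocoupling of the more easily oxidised sinapate, by 5–5 coupling of 4, by O- instead of C-attack on the guaiacyl partner, or by further oxidation of the syringyl phenol of the product. The fallback sets out from phenol 4 and comes back to the route at benzofuran 8, passing by 6 and 7. Purchased syringic acid F1 would be acetylated (Ac2O, pyridine) to 4-acetoxy-3,5-dimethoxybenzoic acid F2. F2 would be homologated (carbonyldiimidazole; then potassium methyl malonate, MgCl2, Et3N, MeCN; acidic work-up) to methyl 3-(4-acetoxy-3,5-dimethoxyphenyl)-3-oxopropanoate F3. F3 and 4 would then be joined by the known iron-catalysed oxidative coupling–annulation of phenols with β-keto esters (FeCl3·6H2O cat., di-tert-butyl peroxide, 1,2-dichloroethane, 100 °C). In it the free ortho carbon of 4 bonds to the α-carbon of F3 and the phenol oxygen condenses on the ketone with loss of water, which should give 8 directly.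

Step 8. The ether cleavage may stall because the aluminium reagent is tied up by the alcohol and the aldehyde, or it may lose selectivity and also cleave the second ring C ether or the 7-OMe. The fallback sets out from 10 and comes back at 11 by oxidative instead of Lewis-acid demethylation. Periodate oxidation (NaIO4, aq. MeCN, 0 °C) of the 2,6-dimethoxyphenol should expel one methoxy group as methanol and give 5-[3-formyl-5-(3-hydroxypropyl)-7-methoxybenzofuran-2-yl]-3-methoxy-1,2-benzoquinone F6. Reduction of F6 at once with aqueous Na2S2O4 should give the catechol 11.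

Step 5. Hydride abstraction may be slow on the acetate-deactivated substrate, and under forcing conditions it may also occur at the benzylic CH2 of the propanoate chain, dehydrogenating it to a cinnamate. The fallback sets out from free phenol 6 (step 4 is left out) and comes back at triol 9. Ag2O (CH2Cl2, rt) should oxidise the syringyl phenol of 6 by two electrons to the ring C p-quinone methide with C2 as methide carbon F4, which is not isolated. A catalytic amount of Et3N should remove its C3–H (α to the ester) and tautomerise it to methyl 2-(4-hydroxy-3,5-dimethoxyphenyl)-7-methoxy-5-(3-methoxy-3-oxopropyl)benzofuran-3-carboxylate F5. LiAlH4 reduction of F5 under the conditions of step 6 should give 9.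

**Further compounds**

F1 | step 3 | syringic acid (purchased) | COc1cc(C(=O)O)cc(OC)c1O
F2 | step 3 | 4-acetoxy-3,5-dimethoxybenzoic acid | COc1cc(C(=O)O)cc(OC)c1OC(C)=O
F3 | step 3 | methyl 3-(4-acetoxy-3,5-dimethoxyphenyl)-3-oxopropanoate | COC(=O)CC(=O)c1cc(OC)c(OC(C)=O)c(OC)c1
F4 | step 5 | ring C p-quinone methide of 6, racemic, one enantiomer drawn (not isolated) | COC(=O)CCc1cc(OC)c2c(c1)[C@@H](C(=O)OC)C(=C1C=C(OC)C(=O)C(OC)=C1)O2
F5 | step 5 | methyl 2-(4-hydroxy-3,5-dimethoxyphenyl)-7-methoxy-5-(3-methoxy-3-oxopropyl)benzofuran-3-carboxylate | COC(=O)CCc1cc(OC)c2oc(-c3cc(OC)c(O)c(OC)c3)c(C(=O)OC)c2c1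
F6 | step 8 | 5-[3-formyl-5-(3-hydroxypropyl)-7-methoxybenzofuran-2-yl]-3-methoxy-1,2-benzoquinone | COC1=CC(-c2oc3c(OC)cc(CCCO)cc3c2C=O)=CC(=O)C1=O
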